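**Plan**

1. Numbering used throughout (daucane): five-membered ring C1(CH3, quaternary)–C2–C3–C4(OH, i-Pr)–C5(H); seven-membered ring C5–C6(OAr)–C7=C8(CH3)–C9(OH)–C10–C1.
2. Retrosynthesis: the anisoate C–O bond and the C9 carbinol (via the C9 enone) are cut first. Then C6–C7 and C9–C10 are cut together, giving a cyclopentane that carries C6 as CHO and C10 as CH2I, and (Z)-3-iodo-2-methylacrolein (C7–C9).
3. Enabling feature: the seven-membered ring holds the 2-ene-1,4-dioxygen unit C6(O)–C7=C8–C9(O). Each carbinol carbon is flanked by a carbon that can carry chromium (sp2 C7; neopentyl C10 beside quaternary C1, no β-hydrogen), so the cycloheptene is the head-to-tail union of two halo-aldehydes.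
4. Forward: the cyclopentane is built first. C1 comes from a Cu-catalysed asymmetric conjugate addition, C5 from enolate hydroxymethylation anti to the silylmethyl group, and C4 from isopropylcerium addition anti to the C5 substituent. The seven-membered ring is then closed in one flask by a Co/Cr-mediated then Ni/Cr-mediated double carbonyl addition.
5. C6 is set in the ring closure (chelate of O4–H and C6=O, attack on the H5 face). C9 is formed unselectively, funnelled through the C9 enone and set by CBS reduction. The ester goes onto O6 while O9 is silylated.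

Key step: step 11

Assumption: the silylmethyl Grignard reagent of step 1 is treated as purchasable (otherwise it is one step from (chloromethyl)dimethylphenylsilane and magnesium).

**Route**

Step 1
Reactants: 1 3-methylcyclopent-2-en-1-one; 2 {[dimethyl(phenyl)silyl]methyl}magnesium chloride
Product: 4 (3S)-3-{[dimethyl(phenyl)silyl]methyl}-3-methyl-1-(trimethylsilyloxy)cyclopent-1-ene, via magnesium enolate 3 (not isolated)
Conditions: Cu(OTf)2 (3 mol%), chiral C2-symmetric imidazolinium salt as NHC precursor (4 mol%, enantiomer giving the 3S centre), Et2O, −30 °C; then TMSCl, Et3N, HMPA, −30 °C to rt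
Reagents that add atoms: chlorotrimethylsilane, C[Si](C)(C)Cl
Why: Copper-catalysed asymmetric conjugate addition of a Grignard reagent to a β-substituted cyclopentenone builds quaternary C1, the chiral NHC–Cu complex choosing the enone face, and O-silylation traps the regiodefined enolate.

Step 2
Reactants: 4; 5 formaldehyde
Product: 6 (2S,3S)-2-(hydroxymethyl)-3-{[dimethyl(phenyl)silyl]methyl}-3-methylcyclopentan-1-one
Conditions: 37% aq. HCHO, Yb(OTf)3 (10 mol%), THF, rt
Reagents that add atoms: none
Why: Lanthanide-triflate Mukaiyama aldol with aqueous formaldehyde introduces C6 at C5 on the face anti to the bulky CH2SiMe2Ph group of the neighbouring quaternary carbon, and this trans isomer is also the one favoured if the α-centre equilibrates.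

Step 3
Reactants: 6
Product: 7 (2S,3S)-3-{[dimethyl(phenyl)silyl]methyl}-3-methyl-2-{[(triisopropylsilyl)oxy]methyl}cyclopentan-1-one
Conditions: TIPSCl, imidazole, DMF, 0 °C to rt
Reagents that add atoms: chlorotriisopropylsilane, CC(C)[Si](Cl)(C(C)C)C(C)C
Why: Silylation of the primary alcohol blocks retro-aldol loss of formaldehyde, gives a non-chelating bulky α-substituent for step 4, and has no aryl–silicon bond that could compete in step 5.

Step 4
Reactants: 7; 8 isopropylmagnesium chloride
Product: 9 (1R,2S,3S)-3-{[dimethyl(phenyl)silyl]methyl}-3-methyl-1-(propan-2-yl)-2-{[(triisopropylsilyl)oxy]methyl}cyclopentan-1-ol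
Conditions: i-PrMgCl, anhydrous CeCl3, THF, −78 to 0 °C
Reagents that add atoms: none
Why: Organocerium 1,2-addition to the hindered, enolisable ketone should occur anti to the adjacent CH2OTIPS group, which sets C4 with the hydroxyl cis to C6 and the isopropyl group trans to it.

Step 5
Reactants: 9
Product: 10 (1R,2S,3S)-3-(hydroxymethyl)-3-methyl-1-(propan-2-yl)-2-{[(triisopropylsilyl)oxy]methyl}cyclopentan-1-ol
Conditions: KBr, AcOOH, NaOAc, AcOH, 0 °C to rt
Reagents that add atoms: peracetic acid, CC(=O)OO
Why: Fleming–Tamao oxidation (ipso-bromodesilylation of the phenyl group, then peracid-induced 1,2-shift from silicon to oxygen) turns the C10–Si bond into C10–OH without touching the tertiary alcohol or the TIPS ether.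

Step 6
Reactants: 10
Product: 11 (1R,2S,3S)-3-(iodomethyl)-3-methyl-1-(propan-2-yl)-2-{[(triisopropylsilyl)oxy]methyl}cyclopentan-1-ol
Conditions: I2, PPh3, imidazole, toluene, 80 °C
Reagents that add atoms: iodine, II
Why: Appel-type iodination of the neopentyl primary alcohol; the tertiary alcohol does not react and cannot close an ether because O4 and C10 lie on opposite faces of the ring.

Step 7
Reactants: 11
Product: 12 (1R,2S,3S)-2-(hydroxymethyl)-3-(iodomethyl)-3-methyl-1-(propan-2-yl)cyclopentan-1-ol
Conditions: TBAF, THF, 0 °C to rt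
Reagents that add atoms: none
Why: Fluoride cleavage of the primary TIPS ether; the neopentyl iodide is inert to fluoride and the trans C6/C10 arrangement prevents intramolecular etherification.

Step 8
Reactants: 12
Product: 13 (1R,2R,5S)-2-hydroxy-5-(iodomethyl)-5-methyl-2-(propan-2-yl)cyclopentane-1-carbaldehyde
Conditions: Dess–Martin periodinane, NaHCO3, CH2Cl2, 0 °C
Reagents that add atoms: none
Why: Dess–Martin oxidation of the primary alcohol under buffered neutral conditions gives the β-hydroxy aldehyde without dehydration, and C5 already has its more stable configuration (CHO trans to i-Pr and CH2I).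

Step 9
Reactants: 14 prop-2-yn-1-ol; 15 methylmagnesium bromide
Product: 17 (Z)-3-iodo-2-methylprop-2-en-1-ol, via alkenylmagnesium chelate 16 (not isolated)
Conditions: MeMgBr (2.5 equiv), CuI (10 mol%), THF, −10 °C to rt; then I2, −78 to 0 °C
Reagents that add atoms: iodine, II
Why: Copper-catalysed carbomagnesiation of the propargylic magnesium alkoxide puts methyl on C2 and magnesium on C3 inside a five-membered chelate, so iodinolysis with retention gives only the Z-iodide.

Step 10
Reactants: 17
Product: 18 (Z)-3-iodo-2-methylprop-2-enal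
Conditions: MnO2, CH2Cl2, rt, dark; used at once
Reagents that add atoms: none
Why: Manganese dioxide oxidation of the allylic alcohol is neutral, so the Z geometry (iodine cis to CHO) should survive if light and acid are excluded.

Step 11
Reactants: 13; 18
Product: 21 (1R,4R,5S,6S)-9-(triethylsilyloxy)dauc-7-ene-4,6-diol as C9 epimers, via chromium alkoxide 19 (not isolated), via triethylsilyl ether 20 (not isolated)
Conditions: CrCl2 (8 equiv), cobalt phthalocyanine (5 mol%), THF/DMF, rt; then TESCl; then dilution, NiCl2 (2 mol%), rt; aq. serine/NaHCO3 work-up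
Reagents that add atoms: chlorotriethylsilane, CC[Si](Cl)(CC)CC
Why: Proposed new method: Co(I) converts the neopentyl C10–I of 13 into a radical that Cr(II) captures (quaternary C1, so no β-hydrogen), and the alkyl–Cr(III) adds 1,2 to the unhindered enal 18 to make C9–C10 while the hindered C6 aldehyde and the alkenyl iodide stay untouched in the absence of nickel; TESCl then releases the O9 chromium alkoxide as silyl ether 20, and NiCl2 switches on oxidative addition at the (Z)-C7–I bond, Ni-to-Cr transmetallation and intramolecular addition of the alkenyl–Cr(III) to C6=O to make C6–C7. The closest known reaction types are the cobalt/chromium-mediated alkylation of aldehydes and the nickel/chromium (Nozaki–Hiyama–Kishi) medium-ring closure, here run in one flask with a catalyst switch. The seven-membered ring closes by a 7-exo-trig 1,2-addition, possible only because iodine and C9 are cis on C7=C8. C6 is set by substrate control: Cr(III) bridges O4–H and the aldehyde oxygen, and the tethered alkenyl group can reach only the H5 face of that chelate, which puts H6 in the crowded sector beside the angular methyl and O6 pseudo-equatorial (6S); C9 forms without control and is corrected in steps 14 and 15. The selectivity the step needs is the order of events, because a C10 radical generated after C6–C7 formation would add 5-exo to the enal; the Co-then-Ni sequence and the steric difference between the two aldehydes secure it.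

Step 12
Reactants: 21; 22 4-methoxybenzoyl chloride
Product: 23 (1R,4R,5S,6S)-4-hydroxy-9-(triethylsilyloxy)dauc-7-en-6-yl 4-methoxybenzoate (C9 epimers)
Conditions: DMAP, Et3N, CH2Cl2, 0 °C to rt
Reagents that add atoms: none
Why: DMAP-catalysed acylation of the only free secondary hydroxyl (O6); the tertiary O4–H is too hindered to react and O9 is masked.

Step 13
Reactants: 23
Product: 24 (1R,4R,5S,6S)-4,9-dihydroxydauc-7-en-6-yl 4-methoxybenzoate (C9 epimers)
Conditions: HF·pyridine, pyridine, THF, 0 °C
Reagents that add atoms: none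
Why: Buffered fluoride cleavage of the secondary TES ether leaves the allylic aryl ester and the tertiary alcohol intact.

Step 14
Reactants: 24
Product: 25 (1R,4R,5S,6S)-4-hydroxy-9-oxodauc-7-en-6-yl 4-methoxybenzoate
Conditions: Dess–Martin periodinane, NaHCO3, CH2Cl2, 0 °C to rt
Reagents that add atoms: none
Why: Dess–Martin oxidation of the allylic C9 alcohol converts both epimers into one enone (stereoconvergence), while the tertiary alcohol cannot be oxidised.

Step 15
Reactants: 25
Product: 26 (1R,4R,5S,6S,9R)-4,9-dihydroxydauc-7-en-6-yl 4-methoxybenzoate (target)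
Conditions: (S)-2-methyl-CBS-oxazaborolidine (20 mol%), catecholborane, toluene, −78 °C
Reagents that add atoms: none
Why: Corey–Bakshi–Shibata 1,2-reduction with the alkenyl C8 as the large group delivers hydride to the α-face, which is also the face anti to the axial angular methyl, so catalyst and substrate should both favour the 9R (9β) alcohol.

**Compound list**

1 | 3-methylcyclopent-2-en-1-one | CC1=CC(=O)CC1 | starting material
2 | {[dimethyl(phenyl)silyl]methyl}magnesium chloride | C[Si](C)(C[Mg]Cl)c1ccccc1 | starting material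
3 | chloromagnesium enolate of (3S)-3-{[dimethyl(phenyl)silyl]methyl}-3-methylcyclopentanone | Cl[Mg]OC1=C[C@](C[Si](C)(C)c2ccccc2)(C)CC1 | intermediate
4 | (3S)-3-{[dimethyl(phenyl)silyl]methyl}-3-methyl-1-(trimethylsilyloxy)cyclopent-1-ene | C[Si](C)(C)OC1=C[C@](C[Si](C)(C)c2ccccc2)(C)CC1 | intermediate
5 | formaldehyde | C=O | starting material
6 | (2S,3S)-2-(hydroxymethyl)-3-{[dimethyl(phenyl)silyl]methyl}-3-methylcyclopentan-1-one | OC[C@@H]1[C@](C[Si](C)(C)c2ccccc2)(C)CCC1=O | intermediate
7 | (2S,3S)-3-{[dimethyl(phenyl)silyl]methyl}-3-methyl-2-{[(triisopropylsilyl)oxy]methyl}cyclopentan-1-one | CC(C)[Si](OC[C@@H]1[C@](C[Si](C)(C)c2ccccc2)(C)CCC1=O)(C(C)C)C(C)C | intermediate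
8 | isopropylmagnesium chloride | CC(C)[Mg]Cl | starting material
9 | (1R,2S,3S)-3-{[dimethyl(phenyl)silyl]methyl}-3-methyl-1-(propan-2-yl)-2-{[(triisopropylsilyl)oxy]methyl}cyclopentan-1-ol | CC(C)[Si](OC[C@@H]1[C@](C[Si](C)(C)c2ccccc2)(C)CC[C@@]1(O)C(C)C)(C(C)C)C(C)C | intermediate
10 | (1R,2S,3S)-3-(hydroxymethyl)-3-methyl-1-(propan-2-yl)-2-{[(triisopropylsilyl)oxy]methyl}cyclopentan-1-ol | CC(C)[Si](OC[C@@H]1[C@](CO)(C)CC[C@@]1(O)C(C)C)(C(C)C)C(C)C | intermediate
11 | (1R,2S,3S)-3-(iodomethyl)-3-methyl-1-(propan-2-yl)-2-{[(triisopropylsilyl)oxy]methyl}cyclopentan-1-ol | CC(C)[Si](OC[C@@H]1[C@](CI)(C)CC[C@@]1(O)C(C)C)(C(C)C)C(C)C | intermediate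
12 | (1R,2S,3S)-2-(hydroxymethyl)-3-(iodomethyl)-3-methyl-1-(propan-2-yl)cyclopentan-1-ol | OC[C@@H]1[C@](CI)(C)CC[C@@]1(O)C(C)C | intermediate
13 | (1R,2R,5S)-2-hydroxy-5-(iodomethyl)-5-methyl-2-(propan-2-yl)cyclopentane-1-carbaldehyde | O=C[C@@H]1[C@](CI)(C)CC[C@@]1(O)C(C)C | intermediate
14 | prop-2-yn-1-ol | C#CCO | starting material
15 | methylmagnesium bromide | C[Mg]Br | starting material
16 | bromomagnesium (Z)-3-(bromomagnesio)-2-methylprop-2-en-1-olate | Br[Mg]/C=C(/C)CO[Mg]Br | intermediate
17 | (Z)-3-iodo-2-methylprop-2-en-1-ol | I/C=C(/C)CO | intermediate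
18 | (Z)-3-iodo-2-methylprop-2-enal | I/C=C(/C)C=O | intermediate
19 | dichlorochromium(III) alkoxide of the acyclic C9–C10 adduct (O9 bound to Cr; C9 epimers) | O=C[C@@H]1[C@](CC(O[Cr](Cl)Cl)/C(C)=C\I)(C)CC[C@@]1(O)C(C)C | intermediate
20 | (1R,2R,5R)-2-hydroxy-5-[(3Z)-4-iodo-3-methyl-2-(triethylsilyloxy)but-3-en-1-yl]-5-methyl-2-(propan-2-yl)cyclopentane-1-carbaldehyde (epimers at the silyloxy carbon) | O=C[C@@H]1[C@](CC(O[Si](CC)(CC)CC)/C(C)=C\I)(C)CC[C@@]1(O)C(C)C | intermediate
21 | (1R,4R,5S,6S)-9-(triethylsilyloxy)dauc-7-ene-4,6-diol, i.e. (3R,3aS,4S,8aR)-6,8a-dimethyl-3-(propan-2-yl)-7-(triethylsilyloxy)-1,2,3,3a,4,7,8,8a-octahydroazulene-3,4-diol (C9 epimers) | O[C@H]1C=C(C)C(O[Si](CC)(CC)CC)C[C@@]2(C)CC[C@@](O)(C(C)C)[C@H]12 | intermediate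
22 | 4-methoxybenzoyl chloride | COc1ccc(C(Cl)=O)cc1 | starting material
23 | (1R,4R,5S,6S)-4-hydroxy-9-(triethylsilyloxy)dauc-7-en-6-yl 4-methoxybenzoate (C9 epimers) | COc1ccc(C(=O)O[C@H]2C=C(C)C(O[Si](CC)(CC)CC)C[C@@]3(C)CC[C@@](O)(C(C)C)[C@H]23)cc1 | intermediate
24 | (1R,4R,5S,6S)-4,9-dihydroxydauc-7-en-6-yl 4-methoxybenzoate (C9 epimers) | COc1ccc(C(=O)O[C@H]2C=C(C)C(O)C[C@@]3(C)CC[C@@](O)(C(C)C)[C@H]23)cc1 | intermediate
25 | (3R,3aS,4S,8aR)-3-hydroxy-6,8a-dimethyl-7-oxo-3-(propan-2-yl)-1,2,3,3a,4,7,8,8a-octahydroazulen-4-yl 4-methoxybenzoate | COc1ccc(C(=O)O[C@H]2C=C(C)C(=O)C[C@@]3(C)CC[C@@](O)(C(C)C)[C@H]23)cc1 | intermediate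
26 | (3R,3aS,4S,7R,8aR)-3,7-dihydroxy-6,8a-dimethyl-3-(propan-2-yl)-1,2,3,3a,4,7,8,8a-octahydroazulen-4-yl 4-methoxybenzoate | COc1ccc(C(=O)O[C@H]2C=C(C)[C@H](O)C[C@@]3(C)CC[C@@](O)(C(C)C)[C@H]23)cc1 | target

**Summary**

Total step count: 15. Longest linear sequence: 13 steps (steps 1–8, then 11–15).

**Steps most likely to fail**

Step 11 (labelled step). The order of events may be lost: 18 may self-couple or isomerise from Z to E, or the alkenyl iodide may be activated before C9–C10 exists. The fallback uses known chemistry and replaces the double carbonyl addition by ring-closing metathesis at C7=C8. It sets out from 12. Cobalt/chromium-mediated addition of the alkyl iodide to methacrolein gives the triol F1 as C9 epimers. Silylation of the primary and the secondary hydroxyl (TESCl, imidazole) gives the bis-silyl ether F2. Swern conditions cleave and oxidise only the primary TES ether to the aldehyde F3. Vinylmagnesium bromide, chelated by the O4 alkoxide, adds on the H5 face to give the (6S)-allylic alcohol F4. A second-generation ruthenium carbene then closes the trisubstituted C7=C8 bond, and the route is rejoined at 21.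

Step 4. Facial selectivity may be poor (the silylmethyl group sits on the face the nucleophile must use), or the hindered ketone may be enolised. The fallback delivers oxygen instead of carbon to C4 and sets out from 7. Kinetic deprotonation and triflation (KHMDS, PhNTf2) give the enol triflate F5. Iron-catalysed coupling with 8 gives the isopropylcyclopentene F6. TBAF frees the homoallylic alcohol F7. Vanadium-catalysed hydroxyl-directed epoxidation (VO(acac)2, t-BuOOH) places the oxirane on the face of the CH2OH group to give the epoxy alcohol F8. LiAlH4 opens it at the secondary carbon to give the diol F9. Selective silylation of the primary hydroxyl (TIPSCl, imidazole) rejoins the route at 9.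

Step 1. Enantioselectivity may be insufficient for this bulky Grignard reagent on a five-membered enone. The fallback is resolution and sets out from 1 and 2. Racemic CuBr·SMe2/TMSCl conjugate addition gives 4 together with its enantiomer, the silyl enol ether F10. Steps 2 and 3 on the racemate give 6 with the hydroxy ketone F11 and 7 with the silyl ether F12. Preparative chiral-phase chromatography separates 7 from F12, and the route continues at 7.

**Further compounds**

F1 | step 11 | (1R,2S,3R)-2-(hydroxymethyl)-3-(2-hydroxy-3-methylbut-3-en-1-yl)-3-methyl-1-(propan-2-yl)cyclopentan-1-ol (carbinol epimers) | OC[C@@H]1[C@](CC(O)C(C)=C)(C)CC[C@@]1(O)C(C)C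
F2 | step 11 | bis(triethylsilyl) ether of F1 at the primary and secondary hydroxyls | CC[Si](CC)(CC)OC[C@@H]1[C@](CC(O[Si](CC)(CC)CC)C(C)=C)(C)CC[C@@]1(O)C(C)C
F3 | step 11 | 2-hydroxy-5-methyl-5-[3-methyl-2-(triethylsilyloxy)but-3-en-1-yl]-2-(propan-2-yl)cyclopentane-1-carbaldehyde (ring configuration as in 20) | O=C[C@@H]1[C@](CC(O[Si](CC)(CC)CC)C(C)=C)(C)CC[C@@]1(O)C(C)C
F4 | step 11 | (S)-configured allylic alcohol from vinyl addition to F3 (1-[(S)-1-hydroxyprop-2-en-1-yl] analogue of F3) | C=C[C@H](O)[C@@H]1[C@](CC(O[Si](CC)(CC)CC)C(C)=C)(C)CC[C@@]1(O)C(C)C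
F5 | step 4 | enol triflate of 7 (cyclopent-1-en-1-yl trifluoromethanesulfonate, double bond towards the ring CH2) | CC(C)[Si](OC[C@@H]1[C@](C[Si](C)(C)c2ccccc2)(C)CC=C1OS(=O)(=O)C(F)(F)F)(C(C)C)C(C)C
F6 | step 4 | 1-isopropylcyclopentene from F5 (TIPS ether) | CC(C)[Si](OC[C@@H]1[C@](C[Si](C)(C)c2ccccc2)(C)CC=C1C(C)C)(C(C)C)C(C)C
F7 | step 4 | homoallylic alcohol from F6 (free CH2OH) | OC[C@@H]1[C@](C[Si](C)(C)c2ccccc2)(C)CC=C1C(C)C
F8 | step 4 | epoxy alcohol from F7, oxirane cis to CH2OH | OC[C@@H]1[C@](C[Si](C)(C)c2ccccc2)(C)C[C@@H]3O[C@]13C(C)C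
F9 | step 4 | (1R,2S,3S)-2-(hydroxymethyl)-3-{[dimethyl(phenyl)silyl]methyl}-3-methyl-1-(propan-2-yl)cyclopentan-1-ol | OC[C@@H]1[C@](C[Si](C)(C)c2ccccc2)(C)CC[C@@]1(O)C(C)C
F10 | step 1 | (3R)-enantiomer of 4 | C[Si](C)(C)OC1=C[C@@](C[Si](C)(C)c2ccccc2)(C)CC1
F11 | step 1 | (2R,3R)-enantiomer of 6 | OC[C@H]1[C@@](C[Si](C)(C)c2ccccc2)(C)CCC1=O
F12 | step 1 | (2R,3R)-enantiomer of 7 | CC(C)[Si](OC[C@H]1[C@@](C[Si](C)(C)c2ccccc2)(C)CCC1=O)(C(C)C)C(C)C
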